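Numbering follows 5,6,7,8-tetrahydronaphthalene-2-carboxylic acid (aromatic ring A, saturated ring B). Everything rests on closing ring B between the methylene C6 and the methyl-bearing benzylic carbon C5. C5 carries only H, CH3 and the ring A carbon C4a, so it can be drawn from a vinyl group on C4a: a chiral copper hydride adds to this vinylarene, the benzylic copper so formed displaces a primary bromide at C6, and one operation gives the C5–C6 bond, ring B, the C5 methyl group and the C5 stereocentre. The precursor is an open-chain ortho-vinylaryl alkyl bromide whose C8 and adjacent side-chain centres come from one iridium/amine dual-catalytic allylation.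

Key step: step 14

Abbreviations: TBS = tert-butyldimethylsilyl; Bn = benzyl.

Assumption: the ligand enantiomers named in steps 9 and 14 are those expected, by analogy with simpler aryl substrates, to give the (3S) benzylic centre and the (5R) centre; if the sense of induction on this substrate is the opposite, the other enantiomer of that ligand is used and nothing else changes.

**Fragment 1 (side-chain aldehyde)**

Step 1
Reactants: 1 (R)-3-bromo-2-methylpropan-1-ol
Product: 2 (R)-(3-bromo-2-methylpropoxy)(tert-butyl)dimethylsilane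
Conditions: TBSCl, imidazole, CH2Cl2, 0 °C to rt
Reagents that add atoms: tert-butyldimethylsilyl chloride, CC(C)(C)[Si](C)(C)Cl
Why: Silyl ether protection of the primary alcohol masks the hydroxyl for the Grignard coupling and leaves the stereocentre untouched.

Step 2
Reactants: 2 (R)-(3-bromo-2-methylpropoxy)(tert-butyl)dimethylsilane
Product: 3 (S)-tert-butyldimethyl[(2-methyloct-7-en-1-yl)oxy]silane
Conditions: CH2=CH(CH2)3MgBr, Li2CuCl4 (cat.), THF/NMP, 0 °C to rt
Reagents that add atoms: 4-pentenylmagnesium bromide, C=CCCC[Mg]Br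
Why: Copper-catalysed sp3–sp3 Grignard cross-coupling (Kochi coupling) at the primary bromide extends the chain without touching the stereocentre, whose descriptor changes only through the priority rules.

Step 3
Reactants: 3 (S)-tert-butyldimethyl[(2-methyloct-7-en-1-yl)oxy]silane
Product: 5 (S)-7-[(tert-butyldimethylsilyl)oxy]-6-methylheptanal, via ozonide 4 (not isolated)
Conditions: O3, CH2Cl2, −78 °C; then PPh3, −78 °C to rt
Reagents that add atoms: ozone, [O-][O+]=O
Why: Ozonolysis with reductive work-up should cleave the terminal alkene to the aldehyde under neutral conditions that spare the silyl ether.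

**Fragment 2 (arene)**

Step 4
Reactants: 6 2-bromo-3-hydroxy-4-methoxybenzaldehyde
Product: 7 2-bromo-3,4-dihydroxybenzaldehyde
Conditions: BBr3, CH2Cl2, −78 °C to rt; then H2O
Reagents that add atoms: none
Why: Lewis acid demethylation of the aryl methyl ether frees the 4-hydroxyl that directs the next substitution.

Step 5
Reactants: 7 2-bromo-3,4-dihydroxybenzaldehyde
Product: 8 2-bromo-3,4-dihydroxy-5-iodobenzaldehyde
Conditions: ICl, AcOH, rt
Reagents that add atoms: iodine monochloride, ICl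
Why: Electrophilic aromatic iodination should go to C5, the only free position ortho to the 4-hydroxyl and meta to the deactivating formyl group, as in the iodination of vanillin.

Step 6
Reactants: 8 2-bromo-3,4-dihydroxy-5-iodobenzaldehyde
Product: 9 3,4-bis(benzyloxy)-2-bromo-5-iodobenzaldehyde
Conditions: BnBr, K2CO3, DMF, 50 °C
Reagents that add atoms: benzyl bromide, BrCc1ccccc1
Why: Williamson etherification of both phenols installs groups that survive every later step and leave by hydrogenolysis at the end.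

Step 7
Reactants: 9 3,4-bis(benzyloxy)-2-bromo-5-iodobenzaldehyde
Product: 10 benzyl 2,3-bis(benzyloxy)-4-bromo-5-formylbenzoate
Conditions: CO (1 atm), BnOH, PdCl2(PPh3)2 (cat.), Et3N, DMF, 60 °C
Reagents that add atoms: carbon monoxide, [C-]#[O+]; benzyl alcohol, OCc1ccccc1
Why: Palladium-catalysed alkoxycarbonylation should take only the C–I bond, because oxidative addition to the doubly ortho-substituted C–Br bond is much slower under CO with triphenylphosphine at this temperature.

Step 8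
Reactants: 10 benzyl 2,3-bis(benzyloxy)-4-bromo-5-formylbenzoate
Product: 11 benzyl 2,3-bis(benzyloxy)-4-bromo-5-(1-hydroxyprop-2-en-1-yl)benzoate (racemic)
Conditions: CH2=CHMgBr, THF, −78 °C; then aq NH4Cl
Reagents that add atoms: vinylmagnesium bromide, C=C[Mg]Br
Why: Grignard 1,2-addition to the aldehyde is much faster at low temperature than attack on the hindered benzyl ester, and the racemic carbinol suffices because the next step is enantioconvergent.

**Union and elaboration**

Step 9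
Reactants: 5 (S)-7-[(tert-butyldimethylsilyl)oxy]-6-methylheptanal; 11 benzyl 2,3-bis(benzyloxy)-4-bromo-5-(1-hydroxyprop-2-en-1-yl)benzoate (racemic)
Product: 13 benzyl 2,3-bis(benzyloxy)-4-bromo-5-[(3S,4S,8S)-9-[(tert-butyldimethylsilyl)oxy]-4-(hydroxymethyl)-8-methylnon-1-en-3-yl]benzoate, via aldehyde 12 (not isolated)
Conditions: 5 (2 equiv), [Ir(cod)Cl]2 (3 mol %), (R)-BINOL-derived phosphoramidite of 5H-dibenz[b,f]azepine (12 mol %), (R)-2-{bis[3,5-bis(trifluoromethyl)phenyl](trimethylsilyloxy)methyl}pyrrolidine (15 mol %), (MeO)2P(O)OH (cat.), ClCH2CH2Cl, 25 °C; then NaBH4, MeOH, 0 °C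
Reagents that add atoms: none
Why: In this stereodivergent iridium/amine dual-catalytic α-allylation of an aldehyde, acid-promoted ionisation of racemic 11 gives an allyl-iridium electrophile whose ligand fixes the benzylic centre (3S) with branched regiochemistry, the enamine of 5 attacks through the face left open by the (R)-prolinol silyl ether to fix the α-centre (4S), and borohydride reduction in the same flask prevents α-epimerisation.

Step 10
Reactants: 13 benzyl 2,3-bis(benzyloxy)-4-bromo-5-[(3S,4S,8S)-9-[(tert-butyldimethylsilyl)oxy]-4-(hydroxymethyl)-8-methylnon-1-en-3-yl]benzoate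
Product: 14 benzyl 2,3-bis(benzyloxy)-4-bromo-5-[(3S,4S,8S)-9-[(tert-butyldimethylsilyl)oxy]-4-{[(tert-butyldimethylsilyl)oxy]methyl}-8-methylnon-1-en-3-yl]benzoate
Conditions: TBSCl, imidazole, DMF, rt
Reagents that add atoms: tert-butyldimethylsilyl chloride, CC(C)(C)[Si](C)(C)Cl
Why: Silyl ether protection removes the last O–H group, which would otherwise compete in the bromination and protonate the organocopper intermediate of the key step.

Step 11
Reactants: 14 benzyl 2,3-bis(benzyloxy)-4-bromo-5-[(3S,4S,8S)-9-[(tert-butyldimethylsilyl)oxy]-4-{[(tert-butyldimethylsilyl)oxy]methyl}-8-methylnon-1-en-3-yl]benzoate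
Product: 16 benzyl 2,3-bis(benzyloxy)-4-bromo-5-[(3S,4S,8S)-9-[(tert-butyldimethylsilyl)oxy]-4-{[(tert-butyldimethylsilyl)oxy]methyl}-1-hydroxy-8-methylnonan-3-yl]benzoate, via alkylborane 15 (not isolated)
Conditions: 9-BBN, THF, 0 °C to rt; then 30% H2O2, aq NaOAc, 0 °C to rt
Reagents that add atoms: hydrogen peroxide, OO
Why: Anti-Markovnikov hydroboration–oxidation with 9-BBN places the hydroxyl on the terminal carbon and leaves the ester, aryl bromide and silyl ethers alone, and the buffered oxidation avoids ester cleavage.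

Step 12
Reactants: 16 benzyl 2,3-bis(benzyloxy)-4-bromo-5-[(3S,4S,8S)-9-[(tert-butyldimethylsilyl)oxy]-4-{[(tert-butyldimethylsilyl)oxy]methyl}-1-hydroxy-8-methylnonan-3-yl]benzoate
Product: 17 benzyl 2,3-bis(benzyloxy)-4-ethenyl-5-[(3S,4S,8S)-9-[(tert-butyldimethylsilyl)oxy]-4-{[(tert-butyldimethylsilyl)oxy]methyl}-1-hydroxy-8-methylnonan-3-yl]benzoate
Conditions: Bu3SnCH=CH2, Pd(PPh3)4 (cat.), toluene, 100 °C
Reagents that add atoms: tributyl(vinyl)stannane, C=C[Sn](CCCC)(CCCC)CCCC
Why: Stille cross-coupling transfers the small vinyl group to the aryl bromide under neutral conditions that the free alcohol, silyl ethers and benzyl ester tolerate.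

Step 13
Reactants: 17 benzyl 2,3-bis(benzyloxy)-4-ethenyl-5-[(3S,4S,8S)-9-[(tert-butyldimethylsilyl)oxy]-4-{[(tert-butyldimethylsilyl)oxy]methyl}-1-hydroxy-8-methylnonan-3-yl]benzoate
Product: 18 benzyl 2,3-bis(benzyloxy)-5-[(3S,4S,8S)-1-bromo-9-[(tert-butyldimethylsilyl)oxy]-4-{[(tert-butyldimethylsilyl)oxy]methyl}-8-methylnonan-3-yl]-4-ethenylbenzoate
Conditions: CBr4, PPh3, CH2Cl2, 0 °C
Reagents that add atoms: carbon tetrabromide, BrC(Br)(Br)Br
Why: The Appel reaction converts the primary alcohol into the primary bromide under near-neutral conditions that spare the vinylarene and the silyl ethers.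

Step 14
Reactants: 18 benzyl 2,3-bis(benzyloxy)-5-[(3S,4S,8S)-1-bromo-9-[(tert-butyldimethylsilyl)oxy]-4-{[(tert-butyldimethylsilyl)oxy]methyl}-8-methylnonan-3-yl]-4-ethenylbenzoate
Product: 19 benzyl (5R,8S)-3,4-bis(benzyloxy)-8-[(2S,6S)-1,7-bis[(tert-butyldimethylsilyl)oxy]-6-methylheptan-2-yl]-5-methyl-5,6,7,8-tetrahydronaphthalene-2-carboxylate
Conditions: Cu(OAc)2 (10 mol %), (R)-DTBM-SEGPHOS (11 mol %), (MeO)2MeSiH, LiOMe, THF, 25 °C
Reagents that add atoms: none
Why: The ligated copper hydride formed from Cu(OAc)2, the bisphosphine and the silane adds across the aryl vinyl group with Markovnikov regiochemistry, so copper sits on the benzylic carbon and the hydride on the terminal carbon, which becomes the C5 methyl group; the benzylic copper then displaces the primary bromide intramolecularly, and LiOMe with the silane regenerates the copper hydride from the copper bromide. The closest known reaction type is the copper hydride-catalysed enantioselective intramolecular hydroalkylation of halide-tethered vinylarenes, applied here to a tetralin closure. Ring B (C4a, C5, C6, C7, C8, C8a) closes in a 6-exo-tet mode at the CH2Br carbon. The C5 configuration is set by the ligand in the hydrocupration and is retained in the alkylation, and the existing C8 centre should reinforce it, because the trans-5,8 product can hold both benzylic substituents pseudoaxial and so avoids peri strain with the C4 benzyloxy group and H1. The step needs hydrocupration of the doubly ortho-substituted vinylarene to outpace reduction of the alkyl bromide, and cyclisation to outpace protonation of the benzylic copper; the absence of any O–H group and the six-membered transition state are meant to secure this, and the esters and ethers are inert to the copper hydride at ambient temperature.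

Step 15
Reactants: 19 benzyl (5R,8S)-3,4-bis(benzyloxy)-8-[(2S,6S)-1,7-bis[(tert-butyldimethylsilyl)oxy]-6-methylheptan-2-yl]-5-methyl-5,6,7,8-tetrahydronaphthalene-2-carboxylate
Product: 21 benzyl (5R,8S)-8-[(2S,6S)-1,7-diacetoxy-6-methylheptan-2-yl]-3,4-bis(benzyloxy)-5-methyl-5,6,7,8-tetrahydronaphthalene-2-carboxylate, via diol 20 (not isolated)
Conditions: TBAF, THF, 0 °C to rt; then Ac2O, Et3N, DMAP, rt
Reagents that add atoms: acetic anhydride, CC(=O)OC(C)=O
Why: Fluoride desilylation followed in the same flask by DMAP-catalysed acetylation converts both primary silyl ethers into acetates while the benzyl ethers and the hindered benzyl ester stay intact.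

Step 16
Reactants: 21 benzyl (5R,8S)-8-[(2S,6S)-1,7-diacetoxy-6-methylheptan-2-yl]-3,4-bis(benzyloxy)-5-methyl-5,6,7,8-tetrahydronaphthalene-2-carboxylate
Product: 22 (5R,8S)-8-[(2S,6S)-1,7-diacetoxy-6-methylheptan-2-yl]-3,4-dihydroxy-5-methyl-5,6,7,8-tetrahydronaphthalene-2-carboxylic acid
Conditions: H2 (1 atm), Pd/C, EtOAc, rt
Reagents that add atoms: none
Why: Catalytic hydrogenolysis cleaves the two benzyl ethers and the benzyl ester in one operation and leaves the alkyl acetates and all four stereocentres untouched.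

**Compound list**

1 | (R)-3-bromo-2-methylpropan-1-ol | OC[C@@H](C)CBr | starting material
2 | (R)-(3-bromo-2-methylpropoxy)(tert-butyl)dimethylsilane | CC(C)(C)[Si](C)(C)OC[C@@H](C)CBr | intermediate
3 | (S)-tert-butyldimethyl[(2-methyloct-7-en-1-yl)oxy]silane | CC(C)(C)[Si](C)(C)OC[C@@H](C)CCCCC=C | intermediate
4 | 3-[(5S)-6-[(tert-butyldimethylsilyl)oxy]-5-methylhexyl]-1,2,4-trioxolane (ozonide) | CC(C)(C)[Si](C)(C)OC[C@@H](C)CCCCC1OCOO1 | intermediate (not isolated)
5 | (S)-7-[(tert-butyldimethylsilyl)oxy]-6-methylheptanal | CC(C)(C)[Si](C)(C)OC[C@@H](C)CCCCC=O | intermediate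
6 | 2-bromo-3-hydroxy-4-methoxybenzaldehyde | O=Cc1ccc(OC)c(O)c1Br | starting material
7 | 2-bromo-3,4-dihydroxybenzaldehyde | O=Cc1ccc(O)c(O)c1Br | intermediate
8 | 2-bromo-3,4-dihydroxy-5-iodobenzaldehyde | O=Cc1cc(I)c(O)c(O)c1Br | intermediate
9 | 3,4-bis(benzyloxy)-2-bromo-5-iodobenzaldehyde | O=Cc1cc(I)c(OCc2ccccc2)c(OCc2ccccc2)c1Br | intermediate
10 | benzyl 2,3-bis(benzyloxy)-4-bromo-5-formylbenzoate | O=Cc1cc(C(=O)OCc2ccccc2)c(OCc2ccccc2)c(OCc2ccccc2)c1Br | intermediate
11 | benzyl 2,3-bis(benzyloxy)-4-bromo-5-(1-hydroxyprop-2-en-1-yl)benzoate (racemic) | C=CC(O)c1cc(C(=O)OCc2ccccc2)c(OCc2ccccc2)c(OCc2ccccc2)c1Br | intermediate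
12 | benzyl 2,3-bis(benzyloxy)-4-bromo-5-[(3S,4S,8S)-9-[(tert-butyldimethylsilyl)oxy]-4-formyl-8-methylnon-1-en-3-yl]benzoate | CC(C)(C)[Si](C)(C)OC[C@@H](C)CCC[C@H](C=O)[C@H](C=C)c1c(Br)c(OCc2ccccc2)c(OCc2ccccc2)c(C(=O)OCc2ccccc2)c1 | intermediate (not isolated)
13 | benzyl 2,3-bis(benzyloxy)-4-bromo-5-[(3S,4S,8S)-9-[(tert-butyldimethylsilyl)oxy]-4-(hydroxymethyl)-8-methylnon-1-en-3-yl]benzoate | CC(C)(C)[Si](C)(C)OC[C@@H](C)CCC[C@H](CO)[C@H](C=C)c1c(Br)c(OCc2ccccc2)c(OCc2ccccc2)c(C(=O)OCc2ccccc2)c1 | intermediate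
14 | benzyl 2,3-bis(benzyloxy)-4-bromo-5-[(3S,4S,8S)-9-[(tert-butyldimethylsilyl)oxy]-4-{[(tert-butyldimethylsilyl)oxy]methyl}-8-methylnon-1-en-3-yl]benzoate | CC(C)(C)[Si](C)(C)OC[C@@H](C)CCC[C@H](CO[Si](C)(C)C(C)(C)C)[C@H](C=C)c1c(Br)c(OCc2ccccc2)c(OCc2ccccc2)c(C(=O)OCc2ccccc2)c1 | intermediate
15 | benzyl 2,3-bis(benzyloxy)-5-[(3S,4S,8S)-1-(9-borabicyclo[3.3.1]nonan-9-yl)-9-[(tert-butyldimethylsilyl)oxy]-4-{[(tert-butyldimethylsilyl)oxy]methyl}-8-methylnonan-3-yl]-4-bromobenzoate | CC(C)(C)[Si](C)(C)OC[C@@H](C)CCC[C@H](CO[Si](C)(C)C(C)(C)C)[C@H](CCB3C4CCCC3CCC4)c1c(Br)c(OCc2ccccc2)c(OCc2ccccc2)c(C(=O)OCc2ccccc2)c1 | intermediate (not isolated)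
16 | benzyl 2,3-bis(benzyloxy)-4-bromo-5-[(3S,4S,8S)-9-[(tert-butyldimethylsilyl)oxy]-4-{[(tert-butyldimethylsilyl)oxy]methyl}-1-hydroxy-8-methylnonan-3-yl]benzoate | CC(C)(C)[Si](C)(C)OC[C@@H](C)CCC[C@H](CO[Si](C)(C)C(C)(C)C)[C@H](CCO)c1c(Br)c(OCc2ccccc2)c(OCc2ccccc2)c(C(=O)OCc2ccccc2)c1 | intermediate
17 | benzyl 2,3-bis(benzyloxy)-4-ethenyl-5-[(3S,4S,8S)-9-[(tert-butyldimethylsilyl)oxy]-4-{[(tert-butyldimethylsilyl)oxy]methyl}-1-hydroxy-8-methylnonan-3-yl]benzoate | CC(C)(C)[Si](C)(C)OC[C@@H](C)CCC[C@H](CO[Si](C)(C)C(C)(C)C)[C@H](CCO)c1c(C=C)c(OCc2ccccc2)c(OCc2ccccc2)c(C(=O)OCc2ccccc2)c1 | intermediate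
18 | benzyl 2,3-bis(benzyloxy)-5-[(3S,4S,8S)-1-bromo-9-[(tert-butyldimethylsilyl)oxy]-4-{[(tert-butyldimethylsilyl)oxy]methyl}-8-methylnonan-3-yl]-4-ethenylbenzoate | CC(C)(C)[Si](C)(C)OC[C@@H](C)CCC[C@H](CO[Si](C)(C)C(C)(C)C)[C@H](CCBr)c1c(C=C)c(OCc2ccccc2)c(OCc2ccccc2)c(C(=O)OCc2ccccc2)c1 | intermediate
19 | benzyl (5R,8S)-3,4-bis(benzyloxy)-8-[(2S,6S)-1,7-bis[(tert-butyldimethylsilyl)oxy]-6-methylheptan-2-yl]-5-methyl-5,6,7,8-tetrahydronaphthalene-2-carboxylate | CC(C)(C)[Si](C)(C)OC[C@@H](C)CCC[C@H](CO[Si](C)(C)C(C)(C)C)[C@@H]1CC[C@@H](C)c2c1cc(C(=O)OCc3ccccc3)c(OCc3ccccc3)c2OCc3ccccc3 | intermediate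
20 | benzyl (5R,8S)-3,4-bis(benzyloxy)-8-[(2S,6S)-1,7-dihydroxy-6-methylheptan-2-yl]-5-methyl-5,6,7,8-tetrahydronaphthalene-2-carboxylate | OC[C@@H](C)CCC[C@H](CO)[C@@H]1CC[C@@H](C)c2c1cc(C(=O)OCc3ccccc3)c(OCc3ccccc3)c2OCc3ccccc3 | intermediate (not isolated)
21 | benzyl (5R,8S)-8-[(2S,6S)-1,7-diacetoxy-6-methylheptan-2-yl]-3,4-bis(benzyloxy)-5-methyl-5,6,7,8-tetrahydronaphthalene-2-carboxylate | CC(=O)OC[C@@H](C)CCC[C@H](COC(C)=O)[C@@H]1CC[C@@H](C)c2c1cc(C(=O)OCc3ccccc3)c(OCc3ccccc3)c2OCc3ccccc3 | intermediate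
22 | (5R,8S)-8-[(2S,6S)-1,7-diacetoxy-6-methylheptan-2-yl]-3,4-dihydroxy-5-methyl-5,6,7,8-tetrahydronaphthalene-2-carboxylic acid | CC(=O)OC[C@@H](C)CCC[C@H](COC(C)=O)[C@@H]1CC[C@@H](C)c2c1cc(C(=O)O)c(O)c2O | target

**Count and risks**

Total step count: 16. Longest linear sequence: 13 steps (steps 4 to 16, from 6).

Steps most likely to fail:

Step 14 (key step). Hydrocupration of the twisted, doubly ortho-substituted vinylarene may be too slow, so that reduction of the alkyl bromide or plain reduction of the alkene takes over, or the facial selectivity of the copper hydride addition may be poor. The fallback is ring-closing metathesis followed by catalyst-controlled hydrogenation; it sets out from 16 and comes back at 19. Stille coupling of 16 with tributyl(isopropenyl)stannane should give the isopropenylarene alcohol F1. Dess–Martin oxidation should give the aldehyde F2, and Wittig methylenation with Ph3P=CH2 should give the diene F3. Ring-closing metathesis with the second-generation Hoveyda–Grubbs catalyst should then close the same C5–C6 bond as an alkene, giving the 7,8-dihydronaphthalene F4. Hydrogenation with a chiral [Ir(cod)(PHOX)]BArF catalyst chosen for the (5R) centre should give 19.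

Step 9. Ionisation of the electron-poor, ortho-bromo carbinol to the allyl-iridium species may be slow, the aldehyde partner may self-condense, or the α-centre may epimerise before reduction and erode the diastereocontrol. The fallback is an enantioselective Ireland–Claisen rearrangement; it sets out from 11 and 5 and comes back at 13. Rhenium-catalysed 1,3-transposition of 11 with Re2O7 should give the (E)-cinnamyl alcohol F5, and Pinnick oxidation of 5 should give the acid F6. Carbodiimide coupling (EDC, DMAP) should join them to the ester F7. A boron-mediated enantioselective Ireland–Claisen rearrangement with a chiral 2-bromo-1,3-bis(arylsulfonyl)-4,5-diphenyl-1,3,2-diazaborolidine and a trialkylamine should give the pentenoic acid F8 through a chair transition state; the amine and solvent are chosen for the enolate geometry that leads to the required relative configuration, and the reagent enantiomer for the absolute sense. Activation as the mixed carbonic anhydride F9 (isobutyl chloroformate, N-methylmorpholine) and reduction with NaBH4 should give 13.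

Step 12. Oxidative addition and transmetalation at the aryl bromide, which is flanked by a benzyloxy group and a branched benzylic carbon, may be slow, so that protodebromination or catalyst decomposition competes. The fallback installs the vinyl group before the branched chain; it sets out from 10 and comes back at 17. Stille coupling of 10, whose bromide is activated by the ortho formyl group, with tributyl(vinyl)stannane should give the vinyl aldehyde F10, and vinylmagnesium bromide should give the dienol F11. The dual-catalytic allylation with 5 should give the aldehyde F12 (not isolated) and, after NaBH4, the alcohol F13; silylation should give the bis-silyl ether F14. 9-BBN reacts far faster with the monosubstituted alkyl alkene than with the hindered vinylarene, so it should give the alkylborane F15 (not isolated) and, after buffered peroxide, 17.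

Further compounds
F1 | step 14 | benzyl 2,3-bis(benzyloxy)-5-[(3S,4S,8S)-9-[(tert-butyldimethylsilyl)oxy]-4-{[(tert-butyldimethylsilyl)oxy]methyl}-1-hydroxy-8-methylnonan-3-yl]-4-(prop-1-en-2-yl)benzoate | CC(C)(C)[Si](C)(C)OC[C@@H](C)CCC[C@H](CO[Si](C)(C)C(C)(C)C)[C@H](CCO)c1c(C(C)=C)c(OCc2ccccc2)c(OCc2ccccc2)c(C(=O)OCc2ccccc2)c1
F2 | step 14 | benzyl 2,3-bis(benzyloxy)-5-[(3S,4S,8S)-9-[(tert-butyldimethylsilyl)oxy]-4-{[(tert-butyldimethylsilyl)oxy]methyl}-8-methyl-1-oxononan-3-yl]-4-(prop-1-en-2-yl)benzoate | CC(C)(C)[Si](C)(C)OC[C@@H](C)CCC[C@H](CO[Si](C)(C)C(C)(C)C)[C@H](CC=O)c1c(C(C)=C)c(OCc2ccccc2)c(OCc2ccccc2)c(C(=O)OCc2ccccc2)c1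
F3 | step 14 | benzyl 2,3-bis(benzyloxy)-5-[(4S,5S,9S)-10-[(tert-butyldimethylsilyl)oxy]-5-{[(tert-butyldimethylsilyl)oxy]methyl}-9-methyldec-1-en-4-yl]-4-(prop-1-en-2-yl)benzoate | CC(C)(C)[Si](C)(C)OC[C@@H](C)CCC[C@H](CO[Si](C)(C)C(C)(C)C)[C@H](CC=C)c1c(C(C)=C)c(OCc2ccccc2)c(OCc2ccccc2)c(C(=O)OCc2ccccc2)c1
F4 | step 14 | benzyl (8S)-3,4-bis(benzyloxy)-8-[(2S,6S)-1,7-bis[(tert-butyldimethylsilyl)oxy]-6-methylheptan-2-yl]-5-methyl-7,8-dihydronaphthalene-2-carboxylate | CC(C)(C)[Si](C)(C)OC[C@@H](C)CCC[C@H](CO[Si](C)(C)C(C)(C)C)[C@@H]1CC=C(C)c2c1cc(C(=O)OCc3ccccc3)c(OCc3ccccc3)c2OCc3ccccc3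
F5 | step 9 | benzyl 2,3-bis(benzyloxy)-4-bromo-5-[(E)-3-hydroxyprop-1-en-1-yl]benzoate | OC/C=C/c1cc(C(=O)OCc2ccccc2)c(OCc2ccccc2)c(OCc2ccccc2)c1Br
F6 | step 9 | (S)-7-[(tert-butyldimethylsilyl)oxy]-6-methylheptanoic acid | CC(C)(C)[Si](C)(C)OC[C@@H](C)CCCCC(=O)O
F7 | step 9 | benzyl 2,3-bis(benzyloxy)-4-bromo-5-[(E)-3-{[(S)-7-[(tert-butyldimethylsilyl)oxy]-6-methylheptanoyl]oxy}prop-1-en-1-yl]benzoate | CC(C)(C)[Si](C)(C)OC[C@@H](C)CCCCC(=O)OC/C=C/c1cc(C(=O)OCc2ccccc2)c(OCc2ccccc2)c(OCc2ccccc2)c1Br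
F8 | step 9 | (2S,3S)-3-[3,4-bis(benzyloxy)-5-(benzyloxycarbonyl)-2-bromophenyl]-2-[(4S)-5-[(tert-butyldimethylsilyl)oxy]-4-methylpentyl]pent-4-enoic acid | CC(C)(C)[Si](C)(C)OC[C@@H](C)CCC[C@H](C(=O)O)[C@H](C=C)c1c(Br)c(OCc2ccccc2)c(OCc2ccccc2)c(C(=O)OCc2ccccc2)c1
F9 | step 9 | mixed anhydride of F8 with isobutyl hydrogen carbonate | CC(C)(C)[Si](C)(C)OC[C@@H](C)CCC[C@H](C(=O)OC(=O)OCC(C)C)[C@H](C=C)c1c(Br)c(OCc2ccccc2)c(OCc2ccccc2)c(C(=O)OCc2ccccc2)c1
F10 | step 12 | benzyl 2,3-bis(benzyloxy)-4-ethenyl-5-formylbenzoate | O=Cc1cc(C(=O)OCc2ccccc2)c(OCc2ccccc2)c(OCc2ccccc2)c1C=C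
F11 | step 12 | benzyl 2,3-bis(benzyloxy)-4-ethenyl-5-(1-hydroxyprop-2-en-1-yl)benzoate (racemic) | C=CC(O)c1cc(C(=O)OCc2ccccc2)c(OCc2ccccc2)c(OCc2ccccc2)c1C=C
F12 | step 12 | benzyl 2,3-bis(benzyloxy)-5-[(3S,4S,8S)-9-[(tert-butyldimethylsilyl)oxy]-4-formyl-8-methylnon-1-en-3-yl]-4-ethenylbenzoate | CC(C)(C)[Si](C)(C)OC[C@@H](C)CCC[C@H](C=O)[C@H](C=C)c1c(C=C)c(OCc2ccccc2)c(OCc2ccccc2)c(C(=O)OCc2ccccc2)c1
F13 | step 12 | benzyl 2,3-bis(benzyloxy)-5-[(3S,4S,8S)-9-[(tert-butyldimethylsilyl)oxy]-4-(hydroxymethyl)-8-methylnon-1-en-3-yl]-4-ethenylbenzoate | CC(C)(C)[Si](C)(C)OC[C@@H](C)CCC[C@H](CO)[C@H](C=C)c1c(C=C)c(OCc2ccccc2)c(OCc2ccccc2)c(C(=O)OCc2ccccc2)c1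
F14 | step 12 | benzyl 2,3-bis(benzyloxy)-5-[(3S,4S,8S)-9-[(tert-butyldimethylsilyl)oxy]-4-{[(tert-butyldimethylsilyl)oxy]methyl}-8-methylnon-1-en-3-yl]-4-ethenylbenzoate | CC(C)(C)[Si](C)(C)OC[C@@H](C)CCC[C@H](CO[Si](C)(C)C(C)(C)C)[C@H](C=C)c1c(C=C)c(OCc2ccccc2)c(OCc2ccccc2)c(C(=O)OCc2ccccc2)c1
F15 | step 12 | benzyl 2,3-bis(benzyloxy)-5-[(3S,4S,8S)-1-(9-borabicyclo[3.3.1]nonan-9-yl)-9-[(tert-butyldimethylsilyl)oxy]-4-{[(tert-butyldimethylsilyl)oxy]methyl}-8-methylnonan-3-yl]-4-ethenylbenzoate | CC(C)(C)[Si](C)(C)OC[C@@H](C)CCC[C@H](CO[Si](C)(C)C(C)(C)C)[C@H](CCB3C4CCCC3CCC4)c1c(C=C)c(OCc2ccccc2)c(OCc2ccccc2)c(C(=O)OCc2ccccc2)c1
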